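**Retrosynthetic overview**

- The strategy rests on ring C: its C4 ketone beside the C3 carbinol is the α-hydroxy ketone that a Rubottom oxidation makes from a C3=C4 enol silane, and that endocyclic alkene of ring C is a metathesis bond. The vinyl group of the C6 side chain sits on a quaternary carbon between the C5 and C7 oxygens and stays out of the metathesis.
- Disconnections, backwards: C3–OH/C4=O to a 4-silyloxyflav-3-ene (face chosen by the C2 aryl group); C3=C4 by ring-closing metathesis of an aryl 1-arylallyl ether carrying an ortho 1-silyloxyvinyl group; O1–C2 by iridium-catalysed branched allylic etherification of a hydroxyacetophenone with a cinnamyl carbonate.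
- The C6 1,1-dimethylallyl group comes from an aromatic Claisen rearrangement of a prenyl ether on 2,4,6-trihydroxyacetophenone. The acetyl group is present from the start and blocks one of the two ortho positions.
- Ring order: rings A and B are bought (2,4,6-trihydroxyacetophenone, methyl 4-hydroxycinnamate); ring C is the only ring formed, in step 10.

Key step: step 10

Remark on the chemistry: the (Sa,Sc,Sc) phosphoramidite is taken as the antipode that gives the (S)-ether, by analogy with the known sense of induction for phenoxide and amine nucleophiles; if the sense is opposite, the mirror-image ligand is used and nothing else changes.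

**Route**

Step 1
Reactants: 1 1-(2,4,6-trihydroxyphenyl)ethanone
Product: 2 1-[2,6-dihydroxy-4-(methoxymethoxy)phenyl]ethanone
Conditions: MOMCl (1.0 equiv), i-Pr2NEt, THF, 0 °C
Reagents that add atoms: chloromethyl methyl ether, COCCl
Why: Williamson-type MOM etherification under weak-base control, in which the 4-OH is the only hydroxyl not hydrogen-bonded to the acetyl carbonyl and the most acidic, so one equivalent of the chloride should go there first.

Step 2
Reactants: 2 1-[2,6-dihydroxy-4-(methoxymethoxy)phenyl]ethanone; 3 prenyl bromide (1-bromo-3-methylbut-2-ene)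
Product: 4 1-[2-hydroxy-4-(methoxymethoxy)-6-(3-methylbut-2-enyloxy)phenyl]ethanone
Conditions: K2CO3, acetone, reflux
Reagents that add atoms: none
Why: Williamson O-alkylation of one of two equivalent phenols, after which the remaining hydroxyl is locked in the hydrogen bond to the carbonyl and reacts much more slowly, so the reaction should stop at the monoether.

Step 3
Reactants: 4 1-[2-hydroxy-4-(methoxymethoxy)-6-(3-methylbut-2-enyloxy)phenyl]ethanone
Product: 5 1-[2,6-dihydroxy-4-(methoxymethoxy)-3-(2-methylbut-3-en-2-yl)phenyl]ethanone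
Conditions: PhNEt2, 195 °C, Ar
Reagents that add atoms: none
Why: Aromatic Claisen rearrangement ([3,3] shift with allyl inversion) in which one ortho carbon carries the acetyl group and cannot rearomatise, so the 1,1-dimethylallyl group should end on the free ortho carbon between the two oxygens, the amine solvent speeding tautomerisation of the dienone ahead of a Cope shift.

Step 4
Reactants: 6 methyl (E)-4-hydroxycinnamate
Product: 7 methyl (E)-3-[4-(methoxymethoxy)phenyl]prop-2-enoate
Conditions: MOMCl, i-Pr2NEt, CH2Cl2, 0 °C to rt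
Reagents that add atoms: chloromethyl methyl ether, COCCl
Why: MOM protection of the phenol by O-alkylation, so that ring B carries the same acid-labile group as ring A.

Step 5
Reactants: 7 methyl (E)-3-[4-(methoxymethoxy)phenyl]prop-2-enoate
Product: 8 (E)-3-[4-(methoxymethoxy)phenyl]prop-2-en-1-ol
Conditions: i-Bu2AlH (2.2 equiv), CH2Cl2, −78 to 0 °C; aq. KNaC4H4O6
Reagents that add atoms: none
Why: 1,2-Reduction of the conjugated ester to the allylic alcohol by the aluminium hydride, which leaves the E alkene and the MOM ether alone.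

Step 6
Reactants: 8 (E)-3-[4-(methoxymethoxy)phenyl]prop-2-en-1-ol
Product: 9 methyl (E)-3-[4-(methoxymethoxy)phenyl]prop-2-enyl carbonate
Conditions: ClCO2Me, pyridine, CH2Cl2, 0 °C
Reagents that add atoms: methyl chloroformate, COC(=O)Cl
Why: Acylation of the primary alcohol with the chloroformate gives the linear allylic carbonate that ionises on iridium.

Step 7
Reactants: 5 1-[2,6-dihydroxy-4-(methoxymethoxy)-3-(2-methylbut-3-en-2-yl)phenyl]ethanone; 9 methyl (E)-3-[4-(methoxymethoxy)phenyl]prop-2-enyl carbonate
Product: 11 1-[2-hydroxy-4-(methoxymethoxy)-6-{(1S)-1-[4-(methoxymethoxy)phenyl]prop-2-enyloxy}-3-(2-methylbut-3-en-2-yl)phenyl]ethanone, via lithium phenoxide 10 (not isolated)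
Conditions: LiOt-Bu (1 equiv to 5), THF; then 9, [Ir(cod)Cl]2 (2 mol%), (Sa,Sc,Sc)-O,O'-(1,1'-binaphthyl-2,2'-diyl) N,N-bis(1-phenylethyl)phosphoramidite (4 mol%, pre-activated with n-PrNH2), THF, rt
Reagents that add atoms: none
Why: Iridium-catalysed asymmetric allylic etherification, in which the cyclometalated iridium–phosphoramidite complex ionises the carbonate to a π-allyl species and the phenoxide attacks its aryl-substituted terminus on the face fixed by the ligand to give the branched (S)-ether, while of the two phenol oxygens only the one next to a ring hydrogen can reach the secondary carbon, the other being walled in by the quaternary side chain and the acetyl group.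

Step 8
Reactants: 11 1-[2-hydroxy-4-(methoxymethoxy)-6-{(1S)-1-[4-(methoxymethoxy)phenyl]prop-2-enyloxy}-3-(2-methylbut-3-en-2-yl)phenyl]ethanone
Product: 13 1-[2,4-bis(methoxymethoxy)-6-{(1S)-1-[4-(methoxymethoxy)phenyl]prop-2-enyloxy}-3-(2-methylbut-3-en-2-yl)phenyl]ethanone, via sodium phenoxide 12 (not isolated)
Conditions: NaH (1.2 equiv), DMF/THF, 0 °C; then MOMCl, 0 °C to rt
Reagents that add atoms: chloromethyl methyl ether, COCCl
Why: Williamson MOM etherification through the sodium phenoxide, needed because this hydroxyl is chelated and hindered, and the small, reactive chloromethyl ether should still reach it.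

Step 9
Reactants: 13 1-[2,4-bis(methoxymethoxy)-6-{(1S)-1-[4-(methoxymethoxy)phenyl]prop-2-enyloxy}-3-(2-methylbut-3-en-2-yl)phenyl]ethanone
Product: 15 tert-butyl{1-[2,4-bis(methoxymethoxy)-6-{(1S)-1-[4-(methoxymethoxy)phenyl]prop-2-enyloxy}-3-(2-methylbut-3-en-2-yl)phenyl]ethenyloxy}dimethylsilane, via potassium enolate 14 (not isolated)
Conditions: KN(SiMe3)2 (1.1 equiv), THF, −78 °C; then TBSCl, −78 to −20 °C; Et3N-buffered work-up
Reagents that add atoms: tert-butyldimethylsilyl chloride, CC(C)(C)[Si](C)(C)Cl
Why: Kinetic deprotonation of the methyl ketone and O-silylation of the potassium enolate (silyl enol ether formation), a base route that keeps Lewis-acidic silyl triflates away from the MOM acetals.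

Step 10
Reactants: 15 tert-butyl{1-[2,4-bis(methoxymethoxy)-6-{(1S)-1-[4-(methoxymethoxy)phenyl]prop-2-enyloxy}-3-(2-methylbut-3-en-2-yl)phenyl]ethenyloxy}dimethylsilane
Product: 16 (2S)-4-(tert-butyldimethylsilyloxy)-5,7-bis(methoxymethoxy)-2-[4-(methoxymethoxy)phenyl]-6-(2-methylbut-3-en-2-yl)-2H-chromene
Conditions: second-generation Grubbs catalyst RuCl2(=CHPh)(H2IMes)(PCy3) (5 mol%, second charge if needed), 1,4-benzoquinone (10 mol%), degassed toluene (0.005 M), 60 °C, Ar sparge, dark
Reagents that add atoms: none
Why: The ruthenium benzylidene exchanges onto the monosubstituted alkene of the allylic ether, the new alkylidene adds across the C=CH2 of the enol silane to a ruthenacyclobutane, and cycloreversion releases the C3=C4 bond and a ruthenium methylidene that carries the chain with loss of ethylene. The closest known reactions are the silyl enol ether–ene ring-closing metathesis that gives cyclic enol silanes (for example 4-silyloxy-1,2-dihydroquinolines from N-allyl-2-(1-silyloxyvinyl)anilines) and the ring-closing metathesis of allyl 2-vinylaryl ethers to 2H-chromenes. Ring C closes as a six-membered ring by alkene–alkene metathesis, with the new double bond endocyclic and both reacting arms held ortho on ring A. No stereocentre is formed; C2, set in step 7, has no bond that the carbene touches and should be kept by working in the dark at 60 °C or below, where electrocyclic opening of the 2H-chromene is not expected. The step needs chemoselectivity among three terminal alkenes: the C6 vinyl group hangs on a quaternary carbon between two MOM ethers, so it should neither load the catalyst at a useful rate nor reach a partner through an unstrained ring, and high dilution holds back dimerisation through the allylic ether alkene. 1,4-Benzoquinone is added to quench ruthenium hydrides that would move the allylic ether double bond.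

Step 11
Reactants: 16 (2S)-4-(tert-butyldimethylsilyloxy)-5,7-bis(methoxymethoxy)-2-[4-(methoxymethoxy)phenyl]-6-(2-methylbut-3-en-2-yl)-2H-chromene
Product: 18 (2R,3R)-3-hydroxy-5,7-bis(methoxymethoxy)-2-[4-(methoxymethoxy)phenyl]-6-(2-methylbut-3-en-2-yl)chroman-4-one, via silyloxy epoxide 17 (not isolated)
Conditions: dimethyldioxirane (1.1 equiv, acetone), CH2Cl2, −78 to −40 °C; then Bu4NF/AcOH (1:1), THF, −20 to 0 °C
Reagents that add atoms: dimethyldioxirane, CC1(C)OO1
Why: Rubottom oxidation, in which the dioxirane should epoxidise the electron-rich enol silane on the face of ring C opposite the C2 aryl group, setting C3 as R with its oxygen trans to the aryl group, and fluoride then removes silicon so that the epoxide collapses to the C4 ketone without touching the C3–O bond, the hindered monosubstituted vinyl group being far slower toward the electrophilic oxidant.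

Step 12
Reactants: 18 (2R,3R)-3-hydroxy-5,7-bis(methoxymethoxy)-2-[4-(methoxymethoxy)phenyl]-6-(2-methylbut-3-en-2-yl)chroman-4-one
Product: 19 (2R,3R)-3,5,7-trihydroxy-2-(4-hydroxyphenyl)-6-(2-methylbut-3-en-2-yl)chroman-4-one
Conditions: HCl (3 M), MeOH, rt to 40 °C
Reagents that add atoms: none
Why: Acid-catalysed acetal exchange with methanol should remove the three MOM groups as dimethoxymethane under conditions in which the trans-dihydroflavonol and the 1,1-dimethylallyl group are stable, so C2 and C3 stay as set.

**Compound list**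

1 | 1-(2,4,6-trihydroxyphenyl)ethanone | CC(=O)c1c(O)cc(O)cc1O | starting material
2 | 1-[2,6-dihydroxy-4-(methoxymethoxy)phenyl]ethanone | CC(=O)c1c(O)cc(OCOC)cc1O | intermediate
3 | prenyl bromide (1-bromo-3-methylbut-2-ene) | CC(C)=CCBr | starting material
4 | 1-[2-hydroxy-4-(methoxymethoxy)-6-(3-methylbut-2-enyloxy)phenyl]ethanone | CC(=O)c1c(O)cc(OCOC)cc1OCC=C(C)C | intermediate
5 | 1-[2,6-dihydroxy-4-(methoxymethoxy)-3-(2-methylbut-3-en-2-yl)phenyl]ethanone | CC(=O)c1c(O)cc(OCOC)c(C(C)(C)C=C)c1O | intermediate
6 | methyl (E)-4-hydroxycinnamate | COC(=O)/C=C/c1ccc(O)cc1 | starting material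
7 | methyl (E)-3-[4-(methoxymethoxy)phenyl]prop-2-enoate | COC(=O)/C=C/c1ccc(OCOC)cc1 | intermediate
8 | (E)-3-[4-(methoxymethoxy)phenyl]prop-2-en-1-ol | OC/C=C/c1ccc(OCOC)cc1 | intermediate
9 | methyl (E)-3-[4-(methoxymethoxy)phenyl]prop-2-enyl carbonate | COC(=O)OC/C=C/c1ccc(OCOC)cc1 | intermediate
10 | lithium 2-acetyl-3-hydroxy-5-(methoxymethoxy)-4-(2-methylbut-3-en-2-yl)phenoxide | [Li+].CC(=O)c1c([O-])cc(OCOC)c(C(C)(C)C=C)c1O | intermediate
11 | 1-[2-hydroxy-4-(methoxymethoxy)-6-{(1S)-1-[4-(methoxymethoxy)phenyl]prop-2-enyloxy}-3-(2-methylbut-3-en-2-yl)phenyl]ethanone | CC(=O)c1c(O[C@@H](C=C)c2ccc(OCOC)cc2)cc(OCOC)c(C(C)(C)C=C)c1O | intermediate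
12 | sodium phenoxide of 11 (anion at the oxygen between the acetyl group and the side chain) | [Na+].CC(=O)c1c(O[C@@H](C=C)c2ccc(OCOC)cc2)cc(OCOC)c(C(C)(C)C=C)c1[O-] | intermediate
13 | 1-[2,4-bis(methoxymethoxy)-6-{(1S)-1-[4-(methoxymethoxy)phenyl]prop-2-enyloxy}-3-(2-methylbut-3-en-2-yl)phenyl]ethanone | CC(=O)c1c(O[C@@H](C=C)c2ccc(OCOC)cc2)cc(OCOC)c(C(C)(C)C=C)c1OCOC | intermediate
14 | potassium enolate of 13 | [K+].C=C([O-])c1c(O[C@@H](C=C)c2ccc(OCOC)cc2)cc(OCOC)c(C(C)(C)C=C)c1OCOC | intermediate
15 | tert-butyl{1-[2,4-bis(methoxymethoxy)-6-{(1S)-1-[4-(methoxymethoxy)phenyl]prop-2-enyloxy}-3-(2-methylbut-3-en-2-yl)phenyl]ethenyloxy}dimethylsilane | C=CC(C)(C)c1c(OCOC)cc(O[C@@H](C=C)c2ccc(OCOC)cc2)c(C(=C)O[Si](C)(C)C(C)(C)C)c1OCOC | intermediate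
16 | (2S)-4-(tert-butyldimethylsilyloxy)-5,7-bis(methoxymethoxy)-2-[4-(methoxymethoxy)phenyl]-6-(2-methylbut-3-en-2-yl)-2H-chromene | C=CC(C)(C)c1c(OCOC)cc2c(c1OCOC)C(O[Si](C)(C)C(C)(C)C)=C[C@@H](c1ccc(OCOC)cc1)O2 | intermediate
17 | (2R,3R,4R)-4-(tert-butyldimethylsilyloxy)-3,4-epoxy-5,7-bis(methoxymethoxy)-2-[4-(methoxymethoxy)phenyl]-6-(2-methylbut-3-en-2-yl)chromane, epoxide oxygen anti to the C2 aryl group | C=CC(C)(C)c1c(OCOC)cc2c(c1OCOC)[C@]3(O[Si](C)(C)C(C)(C)C)O[C@@H]3[C@@H](c4ccc(OCOC)cc4)O2 | intermediate
18 | (2R,3R)-3-hydroxy-5,7-bis(methoxymethoxy)-2-[4-(methoxymethoxy)phenyl]-6-(2-methylbut-3-en-2-yl)chroman-4-one | C=CC(C)(C)c1c(OCOC)cc2c(c1OCOC)C(=O)[C@H](O)[C@@H](c1ccc(OCOC)cc1)O2 | intermediate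
19 | (2R,3R)-3,5,7-trihydroxy-2-(4-hydroxyphenyl)-6-(2-methylbut-3-en-2-yl)chroman-4-one | C=CC(C)(C)c1c(O)cc2c(c1O)C(=O)[C@H](O)[C@@H](c1ccc(O)cc1)O2 | target

**Step count and risk**

Total step count: 12. Longest linear sequence: 9 steps (from 1 through steps 1, 2, 3, 7–12, or from 6 through steps 4–12).

Steps most likely to fail:

1. Step 10 (ring-closing metathesis). The closure onto the hindered, electron-rich 1,1-disubstituted enol silane may be slower than catalyst decay, ruthenium hydrides may shift the allylic ether alkene, or the enol silane may be cleaved on the metal. The fallback closes C3=C4 between two monosubstituted alkenes and adds the C3 and C4 oxygens afterwards. It sets out from ketone 13. NaBH4 (MeOH/THF) should give 1-[2,4-bis(methoxymethoxy)-6-{(1S)-1-[4-(methoxymethoxy)phenyl]prop-2-enyloxy}-3-(2-methylbut-3-en-2-yl)phenyl]ethanol F1 as a mixture of carbinol epimers. Dehydration with Martin sulfurane should give the styrene 1-ethenyl-2,4-bis(methoxymethoxy)-6-{(1S)-1-[4-(methoxymethoxy)phenyl]prop-2-enyloxy}-3-(2-methylbut-3-en-2-yl)benzene F2. Ring-closing metathesis with the second-generation Grubbs catalyst (CH2Cl2, 40 °C) should give (2S)-5,7-bis(methoxymethoxy)-2-[4-(methoxymethoxy)phenyl]-6-(2-methylbut-3-en-2-yl)-2H-chromene F3. Dimethyldioxirane should epoxidise anti to the C2 aryl group to the 2,3-trans 3,4-epoxide F4, which water opens at the benzylic C4 to the (2R,3S,4R)-flavan-3,4-diol F5 (the C4 configuration is of no consequence). MnO2 in CH2Cl2 should oxidise the benzylic C4 carbinol selectively, and the route is rejoined at compound 18.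

2. Step 7 (allylic etherification). The chelated, electron-poor phenoxide attacks slowly and is a good leaving group, so the branched ether may re-ionise on iridium with loss of branched selectivity and enantiomeric purity, or the ring carbon between the oxygens may be allylated instead of oxygen. The fallback separates the enantioselective step from the coupling with the phenol. It sets out from carbonate 9 and diol 5. Carbonate 9 with KOSiEt3, [Ir(cod)Cl]2 and the mirror-image phosphoramidite should give triethyl{(1R)-1-[4-(methoxymethoxy)phenyl]prop-2-enyloxy}silane F6. Bu4NF should free (1R)-1-[4-(methoxymethoxy)phenyl]prop-2-en-1-ol F7. A Mitsunobu reaction of this alcohol with 5 (PPh3, diisopropyl azodicarboxylate, toluene, −20 °C) should join the unhindered phenol oxygen with inversion and return to the route at compound 11.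

3. Step 3 (Claisen rearrangement). The ortho-dienone may leak through a Cope shift to the para carbon and give the linear prenyl isomer, or the freed phenol may add to the new allyl group at 195 °C. The fallback blocks the para position with the acetyl group and makes both ortho positions equivalent. It sets out from compound 1. Alkylation with prenyl bromide 3 (K2CO3, 1 equiv, acetone, rt) at the most acidic, non-chelated 4-OH should give 1-[2,6-dihydroxy-4-(3-methylbut-2-enyloxy)phenyl]ethanone F8. Its Claisen rearrangement (PhNEt2, 190 °C) can only end on the carbon between two oxygens and should give 1-[2,4,6-trihydroxy-3-(2-methylbut-3-en-2-yl)phenyl]ethanone F9. MOMCl (1 equiv) with i-Pr2NEt at the non-chelated 4-OH then returns to the route at compound 5.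

**Further compounds**

F1 | step 10 | 1-[2,4-bis(methoxymethoxy)-6-{(1S)-1-[4-(methoxymethoxy)phenyl]prop-2-enyloxy}-3-(2-methylbut-3-en-2-yl)phenyl]ethanol (both carbinol epimers) | CC(O)c1c(O[C@@H](C=C)c2ccc(OCOC)cc2)cc(OCOC)c(C(C)(C)C=C)c1OCOC
F2 | step 10 | 1-ethenyl-2,4-bis(methoxymethoxy)-6-{(1S)-1-[4-(methoxymethoxy)phenyl]prop-2-enyloxy}-3-(2-methylbut-3-en-2-yl)benzene | C=Cc1c(O[C@@H](C=C)c2ccc(OCOC)cc2)cc(OCOC)c(C(C)(C)C=C)c1OCOC
F3 | step 10 | (2S)-5,7-bis(methoxymethoxy)-2-[4-(methoxymethoxy)phenyl]-6-(2-methylbut-3-en-2-yl)-2H-chromene | C=CC(C)(C)c1c(OCOC)cc2c(c1OCOC)C=C[C@@H](c1ccc(OCOC)cc1)O2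
F4 | step 10 | 2,3-trans 3,4-epoxide of F3, epoxide oxygen anti to the C2 aryl group | C=CC(C)(C)c1c(OCOC)cc2c(c1OCOC)[C@@H]3O[C@@H]3[C@@H](c4ccc(OCOC)cc4)O2
F5 | step 10 | (2R,3S,4R)-5,7-bis(methoxymethoxy)-2-[4-(methoxymethoxy)phenyl]-6-(2-methylbut-3-en-2-yl)chromane-3,4-diol | C=CC(C)(C)c1c(OCOC)cc2c(c1OCOC)[C@@H](O)[C@H](O)[C@@H](c3ccc(OCOC)cc3)O2
F6 | step 7 | triethyl{(1R)-1-[4-(methoxymethoxy)phenyl]prop-2-enyloxy}silane | CC[Si](CC)(CC)O[C@H](C=C)c1ccc(OCOC)cc1
F7 | step 7 | (1R)-1-[4-(methoxymethoxy)phenyl]prop-2-en-1-ol | O[C@H](C=C)c1ccc(OCOC)cc1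
F8 | step 3 | 1-[2,6-dihydroxy-4-(3-methylbut-2-enyloxy)phenyl]ethanone | CC(=O)c1c(O)cc(OCC=C(C)C)cc1O
F9 | step 3 | 1-[2,4,6-trihydroxy-3-(2-methylbut-3-en-2-yl)phenyl]ethanone | CC(=O)c1c(O)cc(O)c(C(C)(C)C=C)c1O
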